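The ratio of Q to free Z in the dawn run reads 0.494 at 3.00 h and 0.475 at 12.0 h, so I freeze it and reckon both new flasks from it.

| setting | dawn | dusk | ochre | green |
|---|---|---|---|---|
| Z | 29 mM | 22 mM | 43 mM | 43 mM |
| G | 51.6 mM | 51.6 mM | 52.0 mM | 100 mM |
| remark | run made earlier | run made earlier |  |  |
| time |  |  | 2.5 d | 2.5 d |

| run | time / h | Z / % | Q / % | X / % | E / % |
|---|---|---|---|---|---|
| dawn | 1.00 | 72.1 | 28.7 | 0.3 | 0 |
| dawn | 2.00 | 66.5 | 31.4 | 1.4 | 0 |
| dawn | 3.00 | 65.2 | 32.2 | 1.6 | 0.9 |
| dawn | 6.00 | 63.3 | 31.7 | 3.3 | 0.9 |
| dawn | 12.0 | 62.3 | 29.6 | 6.1 | 2.3 |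
| dusk | 1.00 | 70.2 | 29.3 | 1.4 | 0 |
| dusk | 3.00 | 64.8 | 33.9 | 2.2 | 1.2 |
| dusk | 6.00 | 63.4 | 32.1 | 4.4 | 1.0 |
| dusk | 8.00 | 62.4 | 32.7 | 5.9 | 0.6 |
| dusk | 12.0 | 59.1 | 30.6 | 6.5 | 2.5 |

(standard deviation of a reading: 0.5 percentage points)

1. which of these there is most of at the end, counted by the Z in it, ochre (X / Q / E / Z)
2. which of these there is most of at the end, counted by the Z in it, green (X / Q / E / Z)
3. how much there is at the end of the one of these that leads, in percent of the Z charged: ochre
4. how much there is at the end of the one of these that leads, in percent of the Z charged: green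

- a reading or a percentage of X counts all its forms, free or not
- a reading of Z is of its free form alone

1. From the last dawn reading I take 0.0117 /mM as the binding quotient, a pre-equilibrium constant: Q over free Z, divided by free G, with G counted as held in Q, X and E alike. The last dusk reading gives 0.0121 /mM.

2. Free Z starts steeply and, in the dawn run, bends near 3.00 h. At that knee the quotient, solved against both charges, puts 31.1% of the Z in Q for ochre and 48.1% for green.

3. Past the knee, the last dawn reading gives Q a first-order drain into X and E of 0.0236 /h, so the Z not yet turned falls in ochre at 0.00734 /h and in green at 0.0114 /h.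

4. Holding those shares to 2.5 d, I reckon ochre's free Z at 44.3%, above X and E together at 35.7%, so I commit to Z leading there. For green I reckon free Z at 26.2%, below X and E together at 49.5%, so the split between X and E names green's leader. The readings reach 20.0% of that time, and I do not carry their split so far.

The forecast gives ochre Z at 49%, above my figure, and green X at 35%: “X leads, though uncertainly”.

The flask gives ochre Z at 48.1% and green E at 35.7%.

    Z + X ⇌ L, settled at all times (K = 13.0 /M)
    X ⇌ E (K = 31.0, k = 0.00120 /min)
    Z + G ⇌ Q (K = 12.0 /M, k = 0.220 /M/min)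
    Z → D (k = 7.70 × 10⁻⁷ /min)
    Q → X (k = 3.90 × 10⁻⁴ /min)

Green's E at 35.7% stands above its X at 11.4%, and in ochre the half-life of free X and E by their exchange, both ways together, is 0.389 d, short against 2.5 d. The binding quotient times green's free G at the end gives 0.817, where Q over free Z stands at 0.828. In the neighbour of ochre charged with 130 mM of G, with 21.5% free Z and 74.5% of its G free at the end, the quotient gives Q 24.4%, and that flask holds 24.7%.

The numbers in the tables stem from a simulated flask for an exercise; scatter was added.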